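The seven-membered ring is closed by inserting a two-carbon unit between C1 and C8 (daucane numbering). Quaternary C1 is alpha to the C2 carbinol of the five-membered ring and alkene carbon C8 carries a methyl group, so C1 is read as the enolate carbon of a C2 ketone and C8 as a methyl ketone. A Schweizer annulation with vinyltriphenylphosphonium bromide then forms C1–C10 by Michael addition and C8=C9 by intramolecular Wittig olefination in one operation and sets the trans ring fusion. The precursor is a regiodefined cyclopentanone silyl enol ether with a beta-alkoxy methyl ketone side chain, assembled from (R)-4-silyloxycyclopentenone by a three-component coupling.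

Key step: step 11

Remark: daucane locants (C1 angular carbon with the C15 methyl, C2, C3, C4 isopropyl-bearing carbon, C5 ring fusion, C6, C7, C8 with the C14 methyl, C9, C10) are used for all intermediates, and the configuration at the benzyloxy carbon of 3 is immaterial because that centre becomes the C8 ketone.

Step 1
Reactants: 1 ethyl (S)-3-hydroxybutanoate
Product: 2 ethyl (S)-3-(benzyloxy)butanoate
Conditions: benzyl 2,2,2-trichloroacetimidate, TfOH (cat.), cyclohexane/CH2Cl2, 0 °C to rt
Reagents that add atoms: benzyl 2,2,2-trichloroacetimidate, ClC(Cl)(Cl)C(=N)OCc1ccccc1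
Why: Acid-catalysed O-benzylation with a trichloroacetimidate should protect the carbinol without base, so the beta-hydroxy ester neither eliminates nor racemises.

Step 2
Reactants: 2 ethyl (S)-3-(benzyloxy)butanoate
Product: 3 (S)-3-(benzyloxy)butanal
Conditions: iBu2AlH (DIBAL-H), CH2Cl2, −78 °C; aq Rochelle salt
Reagents that add atoms: none
Why: Partial ester reduction at low temperature should stop at the aluminium hemiacetal, which releases the aldehyde on work-up.

Step 3
Reactants: 4 (R)-4-[(tert-butyldimethylsilyl)oxy]cyclopent-2-en-1-one, 3 (S)-3-(benzyloxy)butanal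
Product: 7 (2S,3R,4R)-2-[(1S,3S)-3-(benzyloxy)-1-hydroxybutyl]-4-[(tert-butyldimethylsilyl)oxy]-3-methylcyclopentan-1-one, via lithium enolate 5 (not isolated), via chlorozinc enolate 6 (not isolated)
Conditions: Me2CuLi (from MeLi, CuBr·SMe2), Et2O, −78 °C; ZnCl2, THF; then 3, −78 °C; aq NH4Cl
Reagents that add atoms: lithium dimethylcuprate, [Li+].C[Cu-]C; aldehyde 3, O=CC[C@H](C)OCc1ccccc1
Why: In this three-component conjugate addition–aldol coupling (Noyori three-component coupling) the cuprate should add to C1 anti to the C2 silyloxy group, and the (E)-configured cyclic zinc enolate should add to the aldehyde anti to the new methyl group through a chair Zimmerman–Traxler transition state, giving the anti aldol that fixes C5 and C6.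

Step 4
Reactants: 7 aldol adduct
Product: 8 (1R,2S,3R,4R)-2-[(1S,3S)-3-(benzyloxy)-1-hydroxybutyl]-4-[(tert-butyldimethylsilyl)oxy]-3-methyl-1-(propan-2-yl)cyclopentan-1-ol
Conditions: iPrLi, CeCl3, THF, −78 °C
Reagents that add atoms: isopropyllithium, [Li]C(C)C
Why: Organocerium 1,2-addition should suppress enolisation and loss of the beta-silyloxy group, and attack on the C4 carbonyl face opposite the C5 side chain should place the new hydroxyl cis to C6 and the isopropyl group trans.

Step 5
Reactants: 8 diol
Product: 9 O4,O6-isopropylidene acetal (acetonide) of 8, a 1,3-dioxane cis-fused to the cyclopentane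
Conditions: 2,2-dimethoxypropane, PPTS, CH2Cl2, rt
Reagents that add atoms: 2,2-dimethoxypropane, COC(C)(C)OC
Why: Acid-catalysed transacetalisation should tie the cis-disposed tertiary C4 and secondary C6 hydroxyls into a six-membered acetal that masks both for the following steps.

Step 6
Reactants: 9 acetonide silyl ether
Product: 10 C2 alcohol (9 without the silyl group)
Conditions: Bu4NF, THF, rt
Reagents that add atoms: none
Why: Fluoride desilylation should cleave the secondary silyl ether while the acetonide and benzyl ether are inert.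

Step 7
Reactants: 10 C2 alcohol
Product: 11 C2 ketone
Conditions: Dess–Martin periodinane, NaHCO3, CH2Cl2, rt
Reagents that add atoms: none
Why: Dess–Martin oxidation should convert the only free alcohol into the ketone; the C1 centre becomes enolisable and is reset in step 11.

Step 8
Reactants: 11 C2 ketone
Product: 12 C1=C2 triethylsilyl enol ether of 11
Conditions: Et3SiOTf, Et3N, CH2Cl2, 0 °C to rt
Reagents that add atoms: triethylsilyl trifluoromethanesulfonate, CC[Si](CC)(CC)OS(=O)(=O)C(F)(F)F
Why: Soft enolisation with a silyl triflate and an amine should favour the more substituted C1=C2 enol ether, because the C3 methylene is shielded by quaternary C4, so the C1 nucleophile is stored before the second ketone exists.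

Step 9
Reactants: 12 silyl enol ether benzyl ether
Product: 13 C8 secondary alcohol (12 without the benzyl group)
Conditions: H2 (1 atm), Pd(OH)2/C, NaHCO3, EtOAc, rt
Reagents that add atoms: none
Why: Neutral hydrogenolysis of the benzyl ether should leave the hindered tetrasubstituted silyl enol ether and the acetonide untouched, and no other reducible group is present.

Step 10
Reactants: 13 C8 alcohol
Product: 14 C8 methyl ketone carrying the C1=C2 triethylsilyl enol ether
Conditions: Dess–Martin periodinane, pyridine, CH2Cl2, 0 °C to rt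
Reagents that add atoms: none
Why: Buffered Dess–Martin oxidation should form the methyl ketone without acid, so the silyl enol ether is retained.

Step 11
Reactants: 14 methyl ketone silyl enol ether, 15 vinyltriphenylphosphonium bromide
Product: 18 (1R,4R,5S,6S)-4,6-O-isopropylidene-4,6-dihydroxydauc-8-en-2-one, via ammonium enolate 16 (not isolated), via phosphonium ylide 17 (not isolated)
Conditions: 15 (excess), Bu4N[Ph3SiF2] (TBAT), THF/MeCN, −40 °C to rt, then 50 °C
Reagents that add atoms: vinyltriphenylphosphonium bromide 15, C=C[P+](c1ccccc1)(c1ccccc1)c1ccccc1.[Br-]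
Why: Fluoride should cleave the silyl enol ether and release the C1 enolate 16 regiospecifically without a base that could enolise the methyl ketone; conjugate addition of C1 to the vinylphosphonium salt gives ylide 17, whose carbanion C9 adds to the C8 ketone and loses Ph3PO (Schweizer annulation, a tandem Michael addition and intramolecular Wittig olefination, here with a fluoride-generated enolate). The seven-membered ring is closed by 7-exo-trig attack of the ylide carbon on the ketone, and the ring alkene is necessarily cis. The only new stereocentre, quaternary C1, is set in the Michael step by the adjacent C5 centre, because the electrophile should add to the enolate face anti to the C5 side chain, which gives the trans ring fusion with the C15 methyl cis to C6. The step needs reaction at C1 and not at C3 or C7, and olefination faster than proton transfer; the pre-formed tetrasubstituted enol ether, the non-basic trigger, low temperature and the acetonide, which holds C7 gauche to C1, should secure this. Reversible aldol closure of 16 onto the methyl ketone is only a parking state that the irreversible Michael–Wittig sequence drains.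

Step 12
Reactants: 18 tricyclic acetonide ketone
Product: 19 (1R,4R,5S,6S)-4,6-dihydroxydauc-8-en-2-one
Conditions: AcOH/H2O/THF (3:1:1), 40 °C
Reagents that add atoms: none
Why: Mild acetal hydrolysis should free both hydroxyls while the trisubstituted alkene and the beta-hydroxy ketone survive.

Step 13
Reactants: 19 keto diol, 20 4-acetoxybenzoyl chloride
Product: 21 (1R,4R,5S,6S)-4-hydroxy-2-oxodauc-8-en-6-yl 4-acetoxybenzoate
Conditions: 20, Et3N, DMAP, CH2Cl2, 0 °C to rt
Reagents that add atoms: 4-acetoxybenzoyl chloride 20, CC(=O)Oc1ccc(cc1)C(Cl)=O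
Why: DMAP-catalysed acylation should esterify the only secondary hydroxyl (C6), since the tertiary C4 hydroxyl is unreactive and C2 is still a ketone.

Step 14
Reactants: 21 keto ester
Product: 23 (1R,2R,4R,5S,6S)-2,4-dihydroxydauc-8-en-6-yl 4-hydroxybenzoate (target), via acetate-protected diol 22 (not isolated)
Conditions: NaBH4, MeOH, −40 °C; then K2CO3, MeOH, 0 °C
Reagents that add atoms: none
Why: Borohydride reduction should occur on the ketone face opposite the pseudo-axial angular methyl group (as in 17-keto steroids), giving the C2 hydroxyl cis to that methyl and to the C4 hydroxyl, and carbonate-catalysed methanolysis should then remove the more electrophilic phenolic acetate while the hindered benzoate stays.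

Compound list
1 | ethyl (S)-3-hydroxybutanoate | CCOC(=O)C[C@H](C)O | starting material
2 | ethyl (S)-3-(benzyloxy)butanoate | CCOC(=O)C[C@H](C)OCc1ccccc1 | intermediate
3 | (S)-3-(benzyloxy)butanal | O=CC[C@H](C)OCc1ccccc1 | intermediate
4 | (R)-4-[(tert-butyldimethylsilyl)oxy]cyclopent-2-en-1-one | O=C1C=C[C@H](O[Si](C)(C)C(C)(C)C)C1 | starting material
5 | lithium (3R,4R)-4-[(tert-butyldimethylsilyl)oxy]-3-methylcyclopent-1-en-1-olate | C[C@@H]1C=C(O[Li])C[C@H]1O[Si](C)(C)C(C)(C)C | intermediate
6 | chlorozinc enolate corresponding to 5 | C[C@@H]1C=C(O[Zn]Cl)C[C@H]1O[Si](C)(C)C(C)(C)C | intermediate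
7 | (2S,3R,4R)-2-[(1S,3S)-3-(benzyloxy)-1-hydroxybutyl]-4-[(tert-butyldimethylsilyl)oxy]-3-methylcyclopentan-1-one | C[C@H](OCc1ccccc1)C[C@H](O)[C@H]1C(=O)C[C@@H](O[Si](C)(C)C(C)(C)C)[C@@H]1C | intermediate
8 | (1R,2S,3R,4R)-2-[(1S,3S)-3-(benzyloxy)-1-hydroxybutyl]-4-[(tert-butyldimethylsilyl)oxy]-3-methyl-1-(propan-2-yl)cyclopentan-1-ol | C[C@H](OCc1ccccc1)C[C@H](O)[C@H]1[C@](O)(C(C)C)C[C@@H](O[Si](C)(C)C(C)(C)C)[C@@H]1C | intermediate
9 | O4,O6-isopropylidene acetal of 8 | C[C@H](OCc1ccccc1)C[C@@H]2OC(C)(C)O[C@@]3(C(C)C)C[C@@H](O[Si](C)(C)C(C)(C)C)[C@H](C)[C@@H]23 | intermediate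
10 | C2 alcohol from 9 | C[C@H](OCc1ccccc1)C[C@@H]2OC(C)(C)O[C@@]3(C(C)C)C[C@@H](O)[C@H](C)[C@@H]23 | intermediate
11 | C2 ketone from 10 | C[C@H](OCc1ccccc1)C[C@@H]2OC(C)(C)O[C@@]3(C(C)C)CC(=O)[C@H](C)[C@@H]23 | intermediate
12 | C1=C2 triethylsilyl enol ether of 11 | C[C@H](OCc1ccccc1)C[C@@H]2OC(C)(C)O[C@@]3(C(C)C)CC(O[Si](CC)(CC)CC)=C(C)[C@@H]23 | intermediate
13 | C8 alcohol from 12 | C[C@H](O)C[C@@H]2OC(C)(C)O[C@@]3(C(C)C)CC(O[Si](CC)(CC)CC)=C(C)[C@@H]23 | intermediate
14 | C8 methyl ketone with C1=C2 triethylsilyl enol ether | CC(=O)C[C@@H]2OC(C)(C)O[C@@]3(C(C)C)CC(O[Si](CC)(CC)CC)=C(C)[C@@H]23 | intermediate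
15 | vinyltriphenylphosphonium bromide | C=C[P+](c1ccccc1)(c1ccccc1)c1ccccc1.[Br-] | starting material
16 | tetrabutylammonium C1 enolate of the C2 ketone | CC(=O)C[C@@H]2OC(C)(C)O[C@@]3(C(C)C)CC([O-])=C(C)[C@@H]23.CCCC[N+](CCCC)(CCCC)CCCC | intermediate
17 | C1-(2-triphenylphosphoranylideneethyl) diketone (ylide) | CC(=O)C[C@@H]2OC(C)(C)O[C@@]3(C(C)C)CC(=O)[C@](C)(CC=P(c4ccccc4)(c4ccccc4)c4ccccc4)[C@@H]23 | intermediate
18 | (1R,4R,5S,6S)-4,6-O-isopropylidene-4,6-dihydroxydauc-8-en-2-one | CC1=CC[C@@]2(C)C(=O)C[C@]3(C(C)C)OC(C)(C)O[C@@H](C1)[C@H]23 | intermediate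
19 | (1R,4R,5S,6S)-4,6-dihydroxydauc-8-en-2-one | CC1=CC[C@@]2(C)C(=O)C[C@@](O)(C(C)C)[C@@H]2[C@@H](O)C1 | intermediate
20 | 4-acetoxybenzoyl chloride | CC(=O)Oc1ccc(cc1)C(Cl)=O | starting material
21 | (1R,4R,5S,6S)-4-hydroxy-2-oxodauc-8-en-6-yl 4-acetoxybenzoate | CC1=CC[C@@]2(C)C(=O)C[C@@](O)(C(C)C)[C@@H]2[C@@H](OC(=O)c2ccc(OC(C)=O)cc2)C1 | intermediate
22 | (1R,2R,4R,5S,6S)-2,4-dihydroxydauc-8-en-6-yl 4-acetoxybenzoate | CC1=CC[C@@]2(C)[C@H](O)C[C@@](O)(C(C)C)[C@@H]2[C@@H](OC(=O)c2ccc(OC(C)=O)cc2)C1 | intermediate
23 | (1R,2R,4R,5S,6S)-2,4-dihydroxydauc-8-en-6-yl 4-hydroxybenzoate | CC1=CC[C@@]2(C)[C@H](O)C[C@@](O)(C(C)C)[C@@H]2[C@@H](OC(=O)c2ccc(O)cc2)C1 | target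

Total steps: 14. Longest linear sequence: 14 steps from 1 (12 steps from 4).

Steps most likely to fail

Step 11. Proton transfer from the methyl ketone to the enolate or ylide, followed by loss of the C6 oxygen, may compete, as may O-alkylation of the naked enolate or intermolecular olefination. The fallback separates the two bond formations. It sets out from 14: fluoride-triggered regiospecific C-allylation with allyl bromide and TBAT should give the C1-allyl diketone F1, with the allyl group anti to the C5 side chain. Wittig methylenation with Ph3P=CH2 should take place only at the unhindered methyl ketone and give the diene F2. Ring-closing metathesis with second-generation Grubbs catalyst then closes C8=C9 and comes back to the route at 18.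

Step 8. Enolisation may go towards C3, or the silyl triflate may open the acetonide. The fallback fixes the regiochemistry by halogenation instead of silylation. It sets out from 11: bromination with PhNMe3Br3 through the acid-catalysed, more substituted enol should give the tertiary alpha-bromo ketone F3. Reductive silylation with Zn dust and Et3SiCl converts it regiospecifically into 12, where it rejoins the route.

Step 3. The aldol addition may show poor simple diastereoselectivity at C6, or the adduct may undergo retro-aldol cleavage on work-up. The fallback corrects C6 by inversion instead of selection. It sets out from 4 and 3: if the syn aldol F4 predominates, it is carried through the organocerium addition of step 4 to the epimeric diol F5. Mitsunobu esterification of the secondary C6 hydroxyl (4-nitrobenzoic acid, PPh3, DIAD) gives the inverted 4-nitrobenzoate F6, and methanolysis (K2CO3, MeOH) returns to the route at 8.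

Further compounds
F1 | step 11 | C1-allyl diketone (allyl anti to the C5 side chain) | CC(=O)C[C@@H]2OC(C)(C)O[C@@]3(C(C)C)CC(=O)[C@](C)(CC=C)[C@@H]23
F2 | step 11 | C8-methylene diene from F1 | CC(=C)C[C@@H]2OC(C)(C)O[C@@]3(C(C)C)CC(=O)[C@](C)(CC=C)[C@@H]23
F3 | step 8 | C1-bromo derivative of ketone 11 | C[C@H](OCc1ccccc1)C[C@@H]2OC(C)(C)O[C@@]3(C(C)C)CC(=O)[C@](C)(Br)[C@@H]23
F4 | step 3 | C6 epimer of aldol adduct 7 | C[C@H](OCc1ccccc1)C[C@@H](O)[C@H]1C(=O)C[C@@H](O[Si](C)(C)C(C)(C)C)[C@@H]1C
F5 | step 3 | C6 epimer of diol 8 | C[C@H](OCc1ccccc1)C[C@@H](O)[C@H]1[C@](O)(C(C)C)C[C@@H](O[Si](C)(C)C(C)(C)C)[C@@H]1C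
F6 | step 3 | 6-O-(4-nitrobenzoyl) derivative of diol 8 | C[C@H](OCc1ccccc1)C[C@H](OC(=O)c2ccc(cc2)[N+](=O)[O-])[C@H]1[C@](O)(C(C)C)C[C@@H](O[Si](C)(C)C(C)(C)C)[C@@H]1C
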